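(The runs were computed for an exercise.)

**Set-up.** The easy mistake is to treat target as an end product and read its amount off the charge of coupling partner. Starting material and coupling partner give target in a flask that also holds second substrate. I vary c(starting material) and ask what stands at the end.

| flask | starting material | coupling partner | second substrate | remark | time |
|---|---|---|---|---|---|
| midnight | 0.010 M | 0.012 M | 0.10 M | run made earlier |  |
| autumn | 0.075 M | 0.012 M | 0.10 M | run made earlier |  |
| oak | 0.0080 M | 0.0120 M | 0.100 M |  | 4.0 h |
| cedar | 0.012 M | 0.0120 M | 0.100 M |  | 4.0 h |
| larch | 0.020 M | 0.0120 M | 0.100 M |  | 4.0 h |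
| birch | 0.030 M | 0.0120 M | 0.100 M |  | 4.0 h |
| ash | 0.050 M | 0.0120 M | 0.100 M |  | 4.0 h |

| run | time / min | target / % | starting material / % |
|---|---|---|---|
| midnight | 25.0 | 49 | 42 |
| midnight | 50.0 | 56 | 27 |
| midnight | 80.0 | 48 | 19 |
| midnight | 90.0 | 47 | 18 |
| midnight | 120 | 41 | 10 |
| autumn | 25.0 | 9 | 73 |
| autumn | 50.0 | 4 | 66 |
| autumn | 80.0 | 2 | 64 |
| autumn | 90.0 | 1 | 58 |
| autumn | 120 | 0 | 56 |

(scatter of a reading: 1.5 percentage points)

- "hardly changes" means that all values lie within two and a half points (for a concentration: within two and a half percent of the largest)

* amount of target at the end, in percent of the starting material charged for oak, cedar, larch, birch, ash, in this order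
* how the row runs (falls, then rises / rises, then falls / falls all the way / hardly changes / rises all the way)

**The puzzle.** By 120 min the autumn run has lost 0.0330 M of starting material, more than the 0.012 M of coupling partner charged, yet target reads 0%. If the two react one to one, starting material must have another way to go, and target must be going somewhere.

**Attack constant.** Between 25.0 min and 50.0 min the autumn target falls from 9% to 4%, a decay rate of 0.0324 min⁻¹, while c(starting material) averages 0.0521 M. Dividing gives my attack constant 37.3 M⁻¹ h⁻¹, the decay rate of target per unit c(starting material). It puts every loss of target on starting material, and the readings scatter by 1.5 percentage points, so it is rough.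

Its use is a target life, one over the attack constant times c(starting material). At the charge, that life is 201 min in oak and 32.1 min in ash, shorter as the charge rises, against a run of 240 min. So I expect the row to fall, but I give no percentages.

**The forecast.** It expects 14.5%, 13.5%, 4%, 1.1% and 0.1%, so the row falls all the way, on the ground that “the partner caps yield and leftover SM speeds decay”.

**Result.** The flasks give 29.6%, 22.1%, 10.7%, 4.11% and 0.667%, so the row falls all the way.

    starting material + coupling partner → target (k = 280 M⁻¹ h⁻¹)
    second substrate + coupling partner → second product (k = 8.80 M⁻¹ h⁻¹)
    starting material + second substrate → cross product (k = 1.30 M⁻¹ h⁻¹)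
    coupling partner + target → over-reaction product (k = 1.70 M⁻¹ h⁻¹)
    target ⇌ isomer of the product (K = 4.20, k = 0.270 h⁻¹)
    starting material + target → side product (k = 31.0 M⁻¹ h⁻¹)

**Target life.** Ash ends with 35.1% side product, a form that counts double in every percentage, and 35.8% of its starting material left. That remainder gives a target life of 89.7 min, shorter than the run, with target at 0.667%. Oak ends with 6.20% of its starting material left, and through my attack constant that remainder gives a life of 3240 min, longer than the run. That figure counts attack by starting material and no other loss, but oak's target falls from 45.4% at 2.00 h to 29.6% at 4.00 h, while its isomer of the product rises from 24.5% to 40.1%.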